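The data stem from a simulated flask with constants of no real substance; noise was put on by code.

common to all: L 0.20 M; Z 0.20 M

| run | J | X | temperature | remark | time |
|---|---|---|---|---|---|
| beta | 0.44 M | 1.4 mM | 31 °C | run made earlier |  |
| epsilon | 0.44 M | 5 mM | 56 °C | run made earlier |  |
| eta | 0.55 M | 4 mM | 31 °C | run made earlier |  |
| Thursday's | 0.150 M | 4.0 mM | 65 °C |  | 50 min |
| Saturday's | 1.20 M | 2.5 mM | 20 °C |  | 50 min |
| Wednesday's | 2.00 M | 4.0 mM | 50 °C |  | 50 min |
| Monday's | 0.440 M | 4.0 mM | 50 °C |  | 50 min |
| Friday's | 1.20 M | 1.0 mM | 50 °C |  | 50 min |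
| Tuesday's | 0.600 M | 4.0 mM | 50 °C |  | 50 min |

| run | time / min | D / % | E / % |
|---|---|---|---|
| beta | 8.00 | 7 | 0 |
| beta | 10.0 | 8 | 0 |
| beta | 15.0 | 10 | 3 |
| beta | 25.0 | 15 | 0 |
| beta | 40.0 | 26 | 2 |
| beta | 60.0 | 28 | 2 |
| beta | 90.0 | 37 | 2 |
| epsilon | 2.00 | 13 | 0 |
| epsilon | 5.00 | 20 | 2 |
| epsilon | 10.0 | 37 | 3 |
| epsilon | 15.0 | 42 | 4 |
| epsilon | 20.0 | 46 | 5 |
| epsilon | 30.0 | 53 | 9 |
| epsilon | 40.0 | 57 | 10 |
| eta | 8.00 | 6 | 0 |
| eta | 20.0 | 19 | 2 |
| eta | 40.0 | 29 | 3 |
| eta | 60.0 | 35 | 3 |
| eta | 90.0 | 43 | 4 |

(each reading ± 1.5 percentage points)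

- J is single-handed; L and Z are mirror images of each other, charged as a racemate, each of them at the stated concentration
- the earlier runs were read with a standard deviation of 1.5 percentage points
- steps thought possible: J + L -> D; J + Z -> E; L + X <-> Z + X; J + X -> Q
- the handed part of J does not stay in what it makes, so the products of the two hands are mirror images too

* all flasks from highest to lowest excess of D over E, at 50 min (Thursday's / Saturday's / Wednesday's / Monday's / Friday's / Tuesday's)
* the same order at 6.0 h (Thursday's / Saturday's / Wednesday's / Monday's / Friday's / Tuesday's)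
* the excess of D over E of the flask you put first, at 50 min
* the excess of D over E of the flask you put last, at 50 min

- The beta run ends at D 37% and E 2%, and these two amounts measure two rates, that of J on L and that of J on Z. Both attacks share the same J and the same clock, so if nothing else moves L or Z, the logarithm of the L left over the logarithm of the Z left is the ratio of the two rate constants, with J and time cancelled.
- Counting each product against its own enantiomer's charge, beta gives 33.0 and the eta run, at its last reading, 23.6. E stands close to the scatter of 1.5 percentage points, so the two are averaged in powers of ten, giving a logarithm of 1.45 and a reading of 27.9. This is the selectivity factor, the rate of J on L over the rate of J on Z at equal amounts of both.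
- The epsilon run shows the third route, since its D of 57% is more than the half of the substrate that L brought, so X must be turning Z into L there.
- Epsilon's reading at 10.0 min, 21.8, lies below the value at 31 °C. Saturday's is the coldest flask, and this reckoning puts it first. At vanishing conversion, with L equal to Z, the factor read above gives an excess of the factor less one over the factor plus one, 93.1%, which is a starting value and not the excess at 50 min.
- The forecast states “Selectivity is about 25 falling to 15 with heat”. It gives Saturday's > Thursday's > Monday's > Tuesday's > Friday's > Wednesday's at 50 min and Thursday's > Saturday's > Monday's > Tuesday's > Wednesday's > Friday's at 6.0 h, with the first flask at 90% (84% to 95%) and the last at 32% (22% to 42%), a top below the starting value reckoned here.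

    J + L → D (k = 0.00350 M⁻¹ s⁻¹, Ea = 70.0 kJ mol⁻¹)
    J + Z → E (k = 2.00 × 10⁻⁴ M⁻¹ s⁻¹, Ea = 90.0 kJ mol⁻¹)
    L + X ⇌ Z + X, rate k3*[X]*[L] forward; the back reaction follows from the equilibrium constant (k = 0.0530 M⁻¹ s⁻¹, Ea = 48.0 kJ mol⁻¹)
    J + X → Q (k = 0.00130 M⁻¹ s⁻¹, Ea = 57.0 kJ mol⁻¹)
    (constants at 50 °C)

- The flasks stand as Saturday's > Thursday's > Monday's > Tuesday's > Friday's > Wednesday's at 50 min and as Thursday's > Saturday's > Monday's > Tuesday's > Wednesday's > Friday's at 6.0 h, both as forecast, with Saturday's first at 92.6% and Wednesday's last at 26.2%, against the forecast's 32%.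
- Saturday's keeps 45% of its L at 50 min, and the factor then gives E as 1.41% beside the flask's 1.08%.
- The same flask as Saturday's at −5 °C reaches 97.5%, with D at 2.91% and E at 0.0372%, a logarithm of their ratio of 1.89 against 1.45.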